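**Retrosynthetic overview**
1. The target comes from O-demethylation of its 5,7-dimethyl ether 20; pyranone ring C is opened to o-hydroxyacetophenone 17 and methyl benzoate (Claisen condensation, cyclodehydration), and the acetyl group to Friedel–Crafts acetylation of ring A with loss of the one doubly flanked O-methyl group.
2. The N-methylpiperidine comes from an N-H lactam (N-methylation, LiAlH4) that carried a carboxyl group on C3, removed by Barton decarboxylation.
3. Key disconnection: piperidine bonds C2–C3 and C4–C5, giving 2-azadiene ArCH=N–C(OTBS)=CH2 (from 2,4,6-trimethoxybenzaldehyde, LiN(SiMe3)2 and acetyl chloride) and 3-acryloyloxazolidin-2-one, joined by an enantioselective Diels–Alder reaction with Cu(OTf)2 and a bis(oxazoline) ligand.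
4. Enabling feature: in the piperidine ring N1 lies between C2 (the CH bonded to C8 of ring A, an aldimine carbon in disguise) and C6 (a CH2 that can stand at the lactam/silyl imidate level), so C2=N1–C6=C5 is a 2-azadiene and the unsubstituted C3–C4 unit is a two-carbon dienophile.
5. Ring order: ring A and the phenyl ring are bought, the piperidine is formed in step 2, ring C in step 8.

Key step: step 2

Assumption: the cycloaddition is taken to follow the exo mode and the square-planar chelate model known for 1-aryl-3-silyloxy-2-azadienes; the (R,R) ligand is named on that basis, and its mirror image would be used if the sense proved opposite.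

**Step 1**
Reactants: 1 2,4,6-trimethoxybenzaldehyde; 2 acetyl chloride
Product: 5 (E)-N-{1-[(tert-butyldimethylsilyl)oxy]ethenyl}-1-(2,4,6-trimethoxyphenyl)methanimine (2-azadiene), via N-silyl imine 3 (not isolated), via N-acetyl imine 4 (not isolated)
Conditions: LiN(SiMe3)2, THF, 0 °C; Me3SiCl; 2, 0 °C → rt; evaporate; TBSOTf, Et3N, Et2O, 0 °C → rt; filter under Ar, use crude
Reagents that add atoms: lithium bis(trimethylsilyl)amide, [Li]N([Si](C)(C)C)[Si](C)(C)C; tert-butyldimethylsilyl trifluoromethanesulfonate, CC(C)(C)[Si](C)(C)OS(=O)(=O)C(F)(F)F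
Why: Aza-Peterson olefination of the non-enolisable aldehyde should give N-silyl aldimine 3, N-acylation with loss of Me3SiCl gives N-acetyl imine 4 (no enamide tautomer is possible), and O-silylation of its enol form (silyl enol ether formation) gives the 3-silyloxy-2-azadiene with the E C=N bond that places the aryl group outside the diene.

**Step 2**
Reactants: 5 (E)-N-{1-[(tert-butyldimethylsilyl)oxy]ethenyl}-1-(2,4,6-trimethoxyphenyl)methanimine; 6 3-acryloyl-1,3-oxazolidin-2-one
Product: 8 3-{[(2R,3R)-6-oxo-2-(2,4,6-trimethoxyphenyl)piperidin-3-yl]carbonyl}-1,3-oxazolidin-2-one (2,3-trans), via silyl imidate cycloadduct 7 (not isolated)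
Conditions: Cu(OTf)2 (10 mol %), (R,R)-t-Bu-box [2,2'-(propane-2,2-diyl)bis((4R)-4-tert-butyl-4,5-dihydro-1,3-oxazole)] (11 mol %), 4 Å MS, CH2Cl2, −40 °C → rt; then MeOH, rt
Reagents that add atoms: none
Why: The Cu-chelated s-cis acrylimide should react with the electron-rich diene in a normal-demand, strongly asynchronous Diels–Alder reaction (Mukaiyama–Michael/Mannich in the stepwise limit), the CH2 terminus of 5 bonding to the acrylimide β-carbon and the aldimine carbon to the α-carbon, after which methanol cleaves O-silyl imidate 7 to the lactam. The closest known reaction type is the Cu(OTf)2–bis(oxazoline)-catalysed enantioselective Diels–Alder reaction of 1-aryl-3-silyloxy-2-azadienes with 3-acryloyloxazolidin-2-one. The piperidine ring is closed by [4+2] cycloaddition (in the stepwise limit a 6-(enolexo)-endo-trig Mannich closure). The acyl-bearing stereocentre is controlled by the ligand, whose tert-butyl group shields the Re face of the α-carbon in the square-planar divalent copper chelate so that bonding occurs on the Si face; the benzylic stereocentre follows from the E imine geometry and the exo transition state, which should give the 2,3-trans adduct with (R) configuration at the aryl-bearing carbon. The step needs regioselectivity, secured by the 3-silyloxy donor that makes the CH2 terminus the nucleophilic end of the diene, and exo plus facial selectivity, secured by two-point binding of the imide and by the bulky aryl group turning away from the ligand; a minor cis adduct would lead to the antipode after step 4 and is removed here by chromatography or crystallisation.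

**Step 3**
Reactants: 8 3-{[(2R,3R)-6-oxo-2-(2,4,6-trimethoxyphenyl)piperidin-3-yl]carbonyl}-1,3-oxazolidin-2-one
Product: 10 (2R,3R)-6-oxo-2-(2,4,6-trimethoxyphenyl)piperidine-3-carboxylic acid, via peroxy acid 9 (not isolated)
Conditions: LiOH, 30% H2O2, THF/H2O, 0 °C; Na2SO3; HCl to pH 3
Reagents that add atoms: hydrogen peroxide, OO
Why: Hydroperoxide should add selectively to the exocyclic imide carbonyl (LiOOH cleavage of an N-acyloxazolidinone) and sulfite reduces the peroxy acid; the lactam is inert, and epimerisation at the carboxyl-bearing carbon is irrelevant because that centre is removed in step 4 while the benzylic C–H is not acidic.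

**Step 4**
Reactants: 10 (2R,3R)-6-oxo-2-(2,4,6-trimethoxyphenyl)piperidine-3-carboxylic acid
Product: 12 (6R)-6-(2,4,6-trimethoxyphenyl)piperidin-2-one, via thiohydroxamate ester 11 (not isolated)
Conditions: 1-hydroxypyridine-2(1H)-thione, DCC, DMAP (cat.), CH2Cl2, rt, dark; then t-BuSH, THF, hν (tungsten lamp), rt
Reagents that add atoms: none
Why: Barton reductive decarboxylation: the O-acyl thiohydroxamate should fragment under visible light to CO2 and a secondary alkyl radical that takes hydrogen from t-BuSH in a radical chain; the neighbouring benzylic stereocentre is not involved and keeps its (R) configuration.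

**Step 5**
Reactants: 12 (6R)-6-(2,4,6-trimethoxyphenyl)piperidin-2-one
Product: 13 (6R)-1-methyl-6-(2,4,6-trimethoxyphenyl)piperidin-2-one
Conditions: NaH, MeI, THF/DMF, 0 °C → rt
Reagents that add atoms: iodomethane, CI
Why: Deprotonation of the lactam N–H and SN2 N-methylation (amide alkylation); no C–H bond of the substrate is acidic enough to compete.

**Step 6**
Reactants: 13 (6R)-1-methyl-6-(2,4,6-trimethoxyphenyl)piperidin-2-one
Product: 14 (2R)-1-methyl-2-(2,4,6-trimethoxyphenyl)piperidine
Conditions: LiAlH4, THF, reflux; aq. NaOH work-up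
Reagents that add atoms: none
Why: LiAlH4 reduction of a tertiary lactam to the cyclic amine via the iminium ion at the former carbonyl carbon; the aryl methyl ethers and the stereocentre are untouched.

**Step 7**
Reactants: 14 (2R)-1-methyl-2-(2,4,6-trimethoxyphenyl)piperidine; 15 acetic anhydride
Product: 17 1-{2-hydroxy-4,6-dimethoxy-3-[(2R)-1-methylpiperidin-2-yl]phenyl}ethan-1-one, via trimethoxy ketone 16 (not isolated)
Conditions: BF3·OEt2 (4 equiv), then 15, CH2Cl2, 0 °C → rt; aq. NaHCO3
Reagents that add atoms: none
Why: Friedel–Crafts acetylation should occur at the only type of free ring position (the two are equivalent) of the BF3-complexed amine, and BF3 chelated to the new ketone then cleaves the one ortho methoxy group flanked on both sides (acetyl and piperidinyl), which is twisted out of conjugation and the more basic oxygen, as established for acetylation of 4-(2,4,6-trimethoxyphenyl)piperidines; complexing nitrogen with BF3 before the anhydride is added prevents N-acylammonium formation and C–N ionisation.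

**Step 8**
Reactants: 17 1-{2-hydroxy-4,6-dimethoxy-3-[(2R)-1-methylpiperidin-2-yl]phenyl}ethan-1-one; 18 methyl benzoate
Product: 20 5,7-dimethoxy-8-[(2R)-1-methylpiperidin-2-yl]-2-phenyl-4H-chromen-4-one, via 1,3-diketone 19 (not isolated)
Conditions: NaH (5 equiv), DMF, 0 °C → rt; then conc. HCl, rt → 50 °C; Na2CO3
Reagents that add atoms: none
Why: Crossed Claisen condensation of the dianion of 17 with the non-enolisable ester should give the 1,3-diketone, and acid-catalysed cyclodehydration (6-exo-trig attack of the phenol on the benzoyl carbonyl, then loss of water; Baker–Venkataraman-type flavone synthesis) closes ring C through the only free phenol, the one next to the piperidine, which fixes the piperidinyl group at C8.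

**Step 9**
Reactants: 20 5,7-dimethoxy-8-[(2R)-1-methylpiperidin-2-yl]-2-phenyl-4H-chromen-4-one
Product: 21 5,7-dihydroxy-8-[(2R)-1-methylpiperidin-2-yl]-2-phenyl-4H-chromen-4-one (target)
Conditions: BBr3 (6 equiv), CH2Cl2, −78 °C → rt; MeOH, then aq. NaHCO3
Reagents that add atoms: none
Why: Lewis-acid O-demethylation with BBr3 should cleave the carbonyl-chelated 5-methyl ether first and the 7-methyl ether on warming; nitrogen is held as its BBr3 adduct and no heating in protic acid is used, so ionisation of the benzylic C–N bond (retro-Mannich) and racemisation should be avoided.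

**Compound list**
1 | 2,4,6-trimethoxybenzaldehyde | COc1cc(OC)c(C=O)c(OC)c1 | starting material
2 | acetyl chloride | CC(=O)Cl | starting material
3 | (E)-N-(trimethylsilyl)-1-(2,4,6-trimethoxyphenyl)methanimine | COc1cc(OC)c(/C=N/[Si](C)(C)C)c(OC)c1 | intermediate
4 | N-[(E)-(2,4,6-trimethoxyphenyl)methylidene]acetamide | COc1cc(OC)c(/C=N/C(C)=O)c(OC)c1 | intermediate
5 | (E)-N-{1-[(tert-butyldimethylsilyl)oxy]ethenyl}-1-(2,4,6-trimethoxyphenyl)methanimine | COc1cc(OC)c(/C=N/C(=C)O[Si](C)(C)C(C)(C)C)c(OC)c1 | intermediate
6 | 3-acryloyl-1,3-oxazolidin-2-one | C=CC(=O)N1CCOC1=O | starting material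
7 | 3-{[(2R,3R)-6-[(tert-butyldimethylsilyl)oxy]-2-(2,4,6-trimethoxyphenyl)-2,3,4,5-tetrahydropyridin-3-yl]carbonyl}-1,3-oxazolidin-2-one | CC(C)(C)[Si](C)(C)OC1=N[C@@H](c2c(OC)cc(OC)cc2OC)[C@H](C(=O)N2CCOC2=O)CC1 | intermediate
8 | 3-{[(2R,3R)-6-oxo-2-(2,4,6-trimethoxyphenyl)piperidin-3-yl]carbonyl}-1,3-oxazolidin-2-one | O=C1CC[C@@H](C(=O)N2CCOC2=O)[C@H](c2c(OC)cc(OC)cc2OC)N1 | intermediate
9 | (2R,3R)-6-oxo-2-(2,4,6-trimethoxyphenyl)piperidine-3-carboperoxoic acid | O=C1CC[C@@H](C(=O)OO)[C@H](c2c(OC)cc(OC)cc2OC)N1 | intermediate
10 | (2R,3R)-6-oxo-2-(2,4,6-trimethoxyphenyl)piperidine-3-carboxylic acid | O=C1CC[C@@H](C(=O)O)[C@H](c2c(OC)cc(OC)cc2OC)N1 | intermediate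
11 | 2-thioxopyridin-1(2H)-yl (2R,3R)-6-oxo-2-(2,4,6-trimethoxyphenyl)piperidine-3-carboxylate | O=C1CC[C@@H](C(=O)On2ccccc2=S)[C@H](c2c(OC)cc(OC)cc2OC)N1 | intermediate
12 | (6R)-6-(2,4,6-trimethoxyphenyl)piperidin-2-one | O=C1CCC[C@H](c2c(OC)cc(OC)cc2OC)N1 | intermediate
13 | (6R)-1-methyl-6-(2,4,6-trimethoxyphenyl)piperidin-2-one | O=C1CCC[C@H](c2c(OC)cc(OC)cc2OC)N1C | intermediate
14 | (2R)-1-methyl-2-(2,4,6-trimethoxyphenyl)piperidine | CN1CCCC[C@@H]1c1c(OC)cc(OC)cc1OC | intermediate
15 | acetic anhydride | CC(=O)OC(C)=O | starting material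
16 | 1-{2,4,6-trimethoxy-3-[(2R)-1-methylpiperidin-2-yl]phenyl}ethan-1-one | CN1CCCC[C@@H]1c1c(OC)cc(OC)c(C(C)=O)c1OC | intermediate
17 | 1-{2-hydroxy-4,6-dimethoxy-3-[(2R)-1-methylpiperidin-2-yl]phenyl}ethan-1-one | CN1CCCC[C@@H]1c1c(OC)cc(OC)c(C(C)=O)c1O | intermediate
18 | methyl benzoate | COC(=O)c1ccccc1 | starting material
19 | 1-{2-hydroxy-4,6-dimethoxy-3-[(2R)-1-methylpiperidin-2-yl]phenyl}-3-phenylpropane-1,3-dione | CN1CCCC[C@@H]1c1c(OC)cc(OC)c(C(=O)CC(=O)c2ccccc2)c1O | intermediate
20 | 5,7-dimethoxy-8-[(2R)-1-methylpiperidin-2-yl]-2-phenyl-4H-chromen-4-one | CN1CCCC[C@@H]1c1c(OC)cc(OC)c2c(=O)cc(-c3ccccc3)oc12 | intermediate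
21 | 5,7-dihydroxy-8-[(2R)-1-methylpiperidin-2-yl]-2-phenyl-4H-chromen-4-one | CN1CCCC[C@@H]1c1c(O)cc(O)c2c(=O)cc(-c3ccccc3)oc12 | target

**Totals**
Total step count: 9. Longest linear sequence: 9 steps (from 1).

**Steps most likely to fail**

Step 2. The ring closure may stop after the first C–C bond (the stabilised iminium-type intermediate is hydrolysed to open-chain material on work-up), or exo and facial selectivity may erode with the bulky, strongly donating di-ortho-methoxyaryl group, which lowers the enantiomeric purity at the benzylic carbon. The fallback sets out from 1 and uses auxiliary control with stepwise ring construction. Condensation with (S)-2-methylpropane-2-sulfinamide (Ti(OEt)4, THF) gives the N-sulfinyl aldimine F1. Addition of 4-chlorobutylmagnesium bromide (Cl(CH2)4MgBr, CH2Cl2, −48 °C) through the six-membered chelated transition state should give the (R)-configured sulfinamide F2. NaH in DMF closes the ring by N-alkylation to the N-sulfinylpiperidine F3. HCl in MeOH at 0 °C removes the sulfinyl group to give the secondary amine F4. Reductive methylation (aqueous CH2O, NaBH(OAc)3) comes back to the route at 14.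

Step 7. The benzylic C–N bond may ionise under the Lewis-acidic acylating medium (ring opening and racemisation), or the two ortho methoxy groups may not be discriminated in the demethylation. The fallback sets out from 14 and replaces electrophilic substitution by directed metalation. n-BuLi/TMEDA (THF, 0 °C) lithiates the ring carbon between two methoxy groups to give the aryllithium F5. N-Methoxy-N-methylacetamide converts it into ketone 16, which is isolated. BCl3 (CH2Cl2, −78 → 0 °C) then cleaves the doubly flanked, carbonyl-chelated methoxy group in a separate low-temperature operation and comes back to the route at 17.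

Step 9. Once the phenols are free in acidic medium, configuration may be lost by reversible C–N ionisation (retro-Mannich through a quinone-methide-type cation), or the 7-methyl ether may be cleaved incompletely. The fallback sets out from 20 and splits the deprotection into two mechanistically different stages. BCl3 (CH2Cl2, −78 → 0 °C) removes only the chelated 5-O-methyl group to give the 5-hydroxy-7-methoxyflavone F6. The 7-O-methyl group is then cleaved by SN2 attack of NaSEt (DMF, 110 °C) under basic conditions, in which nitrogen is not protonated and cannot leave, and this comes back to the route at 21.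

**Further compounds**
F1 | step 2 | (S,E)-2-methyl-N-[(2,4,6-trimethoxyphenyl)methylidene]propane-2-sulfinamide | CC(C)(C)[S@](=O)/N=C/c1c(OC)cc(OC)cc1OC
F2 | step 2 | (S)-N-[(1R)-5-chloro-1-(2,4,6-trimethoxyphenyl)pentyl]-2-methylpropane-2-sulfinamide | CC(C)(C)[S@](=O)N[C@H](CCCCCl)c1c(OC)cc(OC)cc1OC
F3 | step 2 | (2R)-1-[(S)-tert-butylsulfinyl]-2-(2,4,6-trimethoxyphenyl)piperidine | CC(C)(C)[S@](=O)N1CCCC[C@@H]1c1c(OC)cc(OC)cc1OC
F4 | step 2 | (2R)-2-(2,4,6-trimethoxyphenyl)piperidine | N1CCCC[C@@H]1c1c(OC)cc(OC)cc1OC
F5 | step 7 | {2,4,6-trimethoxy-3-[(2R)-1-methylpiperidin-2-yl]phenyl}lithium | CN1CCCC[C@@H]1c1c(OC)cc(OC)c([Li])c1OC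
F6 | step 9 | 5-hydroxy-7-methoxy-8-[(2R)-1-methylpiperidin-2-yl]-2-phenyl-4H-chromen-4-one | CN1CCCC[C@@H]1c1c(OC)cc(O)c2c(=O)cc(-c3ccccc3)oc12
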